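**Retrosynthetic overview**
1. Target 20 ⇐ hydrogenolysis of tribenzyl ether 19; the (2R) centre of 19 ⇐ kinetic resolution (asymmetric transfer hydrogenation) of racemic flavanone 18.
2. 18 ⇐ oxa-Michael closure of chalcone 17 ⇐ key intermolecular Claisen–Schmidt aldol condensation of methyl ketone 14 (the complete flavone half) with 4-(benzyloxy)benzaldehyde 15.
3. 14 ⇐ Friedel–Crafts acetylation and deallylation of 3-arylflavone 12; the allyl ether marks the oxygen para to the inter-unit bond as the future pyranone oxygen, so only the 6-linked flavanone can form.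
4. 12 ⇐ intermolecular Claisen-type C-acylation of deoxybenzoin 8 with 4-methoxybenzoyl chloride 9, cyclodehydration, 7-O-methylation; 8 ⇐ Hoesch acylation of phloroglucinol 6 with arylacetonitrile 5. The inter-unit bond is the aryl–CH2 bond of 5, carried from 2,4,6-trihydroxybenzaldehyde 1.
5. Ring order: flavone pyranone (ring C of the first unit) first, flavanone pyranone (ring C of the second unit) last, because the flavanone centre is base-labile.

Assumption: the axis between the two units has no descriptor in the target and is treated as freely rotating; only C2 of the flavanone is controlled (benzylated intermediates may show rotamers in NMR).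

**Route**

Step 1
Reactants: 1 2,4,6-trihydroxybenzaldehyde
Product: 2 4-(allyloxy)-2,6-dihydroxybenzaldehyde
Conditions: allyl bromide (1.0 equiv), KHCO3, DMF, 40 °C
Reagents that add atoms: allyl bromide, C=CCBr
Why: Williamson etherification at the most acidic, non-chelated para hydroxyl (the two ortho hydroxyls are hydrogen-bonded to the aldehyde), which tags the future ring oxygen with a group orthogonal to benzyl.

Step 2
Reactants: 2 4-(allyloxy)-2,6-dihydroxybenzaldehyde
Product: 3 4-(allyloxy)-2,6-bis(benzyloxy)benzaldehyde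
Conditions: BnBr (2.5 equiv), K2CO3, DMF, 60 °C
Reagents that add atoms: benzyl bromide, BrCc1ccccc1
Why: Exhaustive Williamson benzylation of the two remaining chelated phenols, giving ethers that survive acid and base and fall off together by hydrogenolysis at the end.

Step 3
Reactants: 3 4-(allyloxy)-2,6-bis(benzyloxy)benzaldehyde
Product: 5 2-[4-(allyloxy)-2,6-bis(benzyloxy)phenyl]acetonitrile, via N-(1-tosylvinyl)formamide 4 (not isolated)
Conditions: TosMIC, KOt-Bu, DME, −35 °C → rt; then MeOH, reflux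
Reagents that add atoms: TosMIC (p-toluenesulfonylmethyl isocyanide), Cc1ccc(cc1)S(=O)(=O)C[N+]#[C-]
Why: van Leusen reductive cyanation: TosMIC adds to the aldehyde, the oxazoline opens to formamide 4, and methanolysis expels formate and sulfinate, giving the homologated nitrile without an ionisable trialkoxybenzyl halide.

Step 4
Reactants: 5 2-[4-(allyloxy)-2,6-bis(benzyloxy)phenyl]acetonitrile; 6 phloroglucinol
Product: 8 2-[4-(allyloxy)-2,6-bis(benzyloxy)phenyl]-1-(2,4,6-trihydroxyphenyl)ethan-1-one, via ketiminium chloride 7 (not isolated)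
Conditions: 6 (2 equiv), ZnCl2, HCl (g), Et2O, 0 °C, 24 h; then H2O, reflux
Reagents that add atoms: water, O
Why: Houben–Hoesch acylation: the HCl-activated nitrile acylates symmetric, highly nucleophilic phloroglucinol (in excess so it outcompetes the arene of 5), and hydrolysis of salt 7 gives the ketone with no regiochemical ambiguity.

Step 5
Reactants: 8 2-[4-(allyloxy)-2,6-bis(benzyloxy)phenyl]-1-(2,4,6-trihydroxyphenyl)ethan-1-one; 9 4-methoxybenzoyl chloride
Product: 11 3-[4-(allyloxy)-2,6-bis(benzyloxy)phenyl]-5,7-dihydroxy-2-(4-methoxyphenyl)-4H-chromen-4-one, via 1,3-diketone 10 (not isolated)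
Conditions: LiN(SiMe3)2 (5 equiv), THF, −78 → −10 °C; 9 (1.1 equiv), −78 °C → rt; then TsOH·H2O (cat.), AcOH, 80 °C
Reagents that add atoms: none
Why: Intermolecular Claisen-type C-acylation of the lithium enolate (phenols masked as lithium phenoxides) gives diketone 10, any O-aroyl ester converging on 10 by Baker–Venkataraman shift under the excess base; acid-catalysed cyclodehydration through either equivalent ortho hydroxyl then closes the flavone ring.

Step 6
Reactants: 11 3-[4-(allyloxy)-2,6-bis(benzyloxy)phenyl]-5,7-dihydroxy-2-(4-methoxyphenyl)-4H-chromen-4-one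
Product: 12 3-[4-(allyloxy)-2,6-bis(benzyloxy)phenyl]-5-hydroxy-7-methoxy-2-(4-methoxyphenyl)-4H-chromen-4-one
Conditions: MeI (1.1 equiv), K2CO3, acetone, rt
Reagents that add atoms: iodomethane, CI
Why: Williamson methylation selective for the acidic 7-OH, because the 5-OH is deactivated by its hydrogen bond to the C4 carbonyl.

Step 7
Reactants: 12 3-[4-(allyloxy)-2,6-bis(benzyloxy)phenyl]-5-hydroxy-7-methoxy-2-(4-methoxyphenyl)-4H-chromen-4-one
Product: 13 3-[3-acetyl-4-(allyloxy)-2,6-bis(benzyloxy)phenyl]-5-hydroxy-7-methoxy-2-(4-methoxyphenyl)-4H-chromen-4-one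
Conditions: AcOH, (CF3CO)2O, CH2Cl2, 0 °C → rt; aq. NaHCO3 work-up
Reagents that add atoms: acetic acid, CC(=O)O
Why: Lewis-acid-free Friedel–Crafts acetylation by acetyl trifluoroacetate attacks the phloroglucinol triether ring, the most electron-rich arene, at one of its two equivalent free positions, and the new ketone blocks a second acylation.

Step 8
Reactants: 13 3-[3-acetyl-4-(allyloxy)-2,6-bis(benzyloxy)phenyl]-5-hydroxy-7-methoxy-2-(4-methoxyphenyl)-4H-chromen-4-one
Product: 14 3-[3-acetyl-2,6-bis(benzyloxy)-4-hydroxyphenyl]-5-hydroxy-7-methoxy-2-(4-methoxyphenyl)-4H-chromen-4-one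
Conditions: Pd(PPh3)4 (5 mol %), morpholine, THF, rt
Reagents that add atoms: none
Why: Tsuji–Trost deallylation: zerovalent palladium ionises the allyl aryl ether and morpholine traps the allyl unit, leaving benzyl ethers intact and freeing only the phenol ortho to the acetyl and para to the inter-unit bond.

Step 9
Reactants: 14 3-[3-acetyl-2,6-bis(benzyloxy)-4-hydroxyphenyl]-5-hydroxy-7-methoxy-2-(4-methoxyphenyl)-4H-chromen-4-one; 15 4-(benzyloxy)benzaldehyde
Product: 17 3-{2,6-bis(benzyloxy)-3-[(E)-3-(4-benzyloxyphenyl)prop-2-enoyl]-4-hydroxyphenyl}-5-hydroxy-7-methoxy-2-(4-methoxyphenyl)-4H-chromen-4-one, via aldol adduct 16 (not isolated)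
Conditions: 15 (1.5 equiv), KOH (aq), EtOH/THF, rt; then HCl (aq) to pH 4
Reagents that add atoms: none
Why: Claisen–Schmidt crossed aldol condensation: the methyl ketone is the only enolisable carbonyl and the aldehyde cannot enolise, so adduct 16 forms and dehydrates (E1cB) to the E-chalcone, joining the two fragments.

Step 10
Reactants: 17 the E-chalcone
Product: 18 rac-5,7-bis(benzyloxy)-2-[4-(benzyloxy)phenyl]-6-[5-hydroxy-7-methoxy-2-(4-methoxyphenyl)-4-oxo-4H-chromen-3-yl]chroman-4-one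
Conditions: NaOAc, EtOH, reflux
Reagents that add atoms: none
Why: Intramolecular oxa-Michael addition of the only free ortho phenol (the other ortho oxygen is benzylated, so only the 6-linked flavanone can form); the 6'-benzyloxy group favours the closed form, and C2 is formed as a racemate.

Step 11
Reactants: 18 the racemic flavanone
Product: 19 (2R)-5,7-bis(benzyloxy)-2-[4-(benzyloxy)phenyl]-6-[5-hydroxy-7-methoxy-2-(4-methoxyphenyl)-4-oxo-4H-chromen-3-yl]chroman-4-one
Conditions: RuCl[(S,S)-TsDPEN](p-cymene) (2 mol %), HCO2H/Et3N (5:2), EtOAc, 40 °C, to ca. 55% conversion; chromatography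
Reagents that add atoms: none
Why: Kinetic resolution by Noyori asymmetric transfer hydrogenation: the (S,S)-catalyst delivers hydride to the face giving the (4S)-alcohol, which is the matched cis face only for the (2S)-ketone, so that enantiomer is reduced to the (2S,4S)-flavan-4-ol and the (2R)-ketone is recovered in high ee (at most 50% yield).

Step 12
Reactants: 19 the (2R)-tribenzyl flavanone
Product: 20 (2R)-5,7-dihydroxy-6-[5-hydroxy-7-methoxy-2-(4-methoxyphenyl)-4-oxo-4H-chromen-3-yl]-2-(4-hydroxyphenyl)chroman-4-one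
Conditions: H2 (1 atm), Pd/C (10%), EtOAc/MeOH, rt
Reagents that add atoms: none
Why: Hydrogenolysis of the three benzyl aryl ethers under neutral conditions, which cannot open the flavanone by retro-oxa-Michael reaction, so C2 stays R.

**Compound list**
1 | 2,4,6-trihydroxybenzaldehyde | O=Cc1c(O)cc(O)cc1O | starting material
2 | 4-(allyloxy)-2,6-dihydroxybenzaldehyde | O=Cc1c(O)cc(OCC=C)cc1O | intermediate
3 | 4-(allyloxy)-2,6-bis(benzyloxy)benzaldehyde | O=Cc1c(OCc2ccccc2)cc(OCC=C)cc1OCc1ccccc1 | intermediate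
4 | N-{2-[4-(allyloxy)-2,6-bis(benzyloxy)phenyl]-1-tosylethenyl}formamide (not isolated) | O=CNC(=Cc1c(OCc2ccccc2)cc(OCC=C)cc1OCc1ccccc1)S(=O)(=O)c1ccc(C)cc1 | intermediate
5 | 2-[4-(allyloxy)-2,6-bis(benzyloxy)phenyl]acetonitrile | N#CCc1c(OCc2ccccc2)cc(OCC=C)cc1OCc1ccccc1 | intermediate
6 | phloroglucinol (benzene-1,3,5-triol) | Oc1cc(O)cc(O)c1 | starting material
7 | 2-[4-(allyloxy)-2,6-bis(benzyloxy)phenyl]-1-(2,4,6-trihydroxyphenyl)ethan-1-iminium chloride (not isolated) | [Cl-].[NH2+]=C(Cc1c(OCc2ccccc2)cc(OCC=C)cc1OCc1ccccc1)c1c(O)cc(O)cc1O | intermediate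
8 | 2-[4-(allyloxy)-2,6-bis(benzyloxy)phenyl]-1-(2,4,6-trihydroxyphenyl)ethan-1-one | O=C(Cc1c(OCc2ccccc2)cc(OCC=C)cc1OCc1ccccc1)c1c(O)cc(O)cc1O | intermediate
9 | 4-methoxybenzoyl chloride | COc1ccc(cc1)C(Cl)=O | starting material
10 | 2-[4-(allyloxy)-2,6-bis(benzyloxy)phenyl]-1-(4-methoxyphenyl)-3-(2,4,6-trihydroxyphenyl)propane-1,3-dione (not isolated) | COc1ccc(cc1)C(=O)C(c1c(OCc2ccccc2)cc(OCC=C)cc1OCc1ccccc1)C(=O)c1c(O)cc(O)cc1O | intermediate
11 | 3-[4-(allyloxy)-2,6-bis(benzyloxy)phenyl]-5,7-dihydroxy-2-(4-methoxyphenyl)-4H-chromen-4-one | COc1ccc(cc1)-c1oc2cc(O)cc(O)c2c(=O)c1-c1c(OCc2ccccc2)cc(OCC=C)cc1OCc1ccccc1 | intermediate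
12 | 3-[4-(allyloxy)-2,6-bis(benzyloxy)phenyl]-5-hydroxy-7-methoxy-2-(4-methoxyphenyl)-4H-chromen-4-one | COc1ccc(cc1)-c1oc2cc(OC)cc(O)c2c(=O)c1-c1c(OCc2ccccc2)cc(OCC=C)cc1OCc1ccccc1 | intermediate
13 | 3-[3-acetyl-4-(allyloxy)-2,6-bis(benzyloxy)phenyl]-5-hydroxy-7-methoxy-2-(4-methoxyphenyl)-4H-chromen-4-one | COc1ccc(cc1)-c1oc2cc(OC)cc(O)c2c(=O)c1-c1c(OCc2ccccc2)c(C(C)=O)c(OCC=C)cc1OCc1ccccc1 | intermediate
14 | 3-[3-acetyl-2,6-bis(benzyloxy)-4-hydroxyphenyl]-5-hydroxy-7-methoxy-2-(4-methoxyphenyl)-4H-chromen-4-one | COc1ccc(cc1)-c1oc2cc(OC)cc(O)c2c(=O)c1-c1c(OCc2ccccc2)c(C(C)=O)c(O)cc1OCc1ccccc1 | intermediate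
15 | 4-(benzyloxy)benzaldehyde | O=Cc1ccc(OCc2ccccc2)cc1 | starting material
16 | 3-{2,6-bis(benzyloxy)-3-[3-(4-benzyloxyphenyl)-3-hydroxypropanoyl]-4-hydroxyphenyl}-5-hydroxy-7-methoxy-2-(4-methoxyphenyl)-4H-chromen-4-one (racemic, not isolated) | COc1ccc(cc1)-c1oc2cc(OC)cc(O)c2c(=O)c1-c1c(OCc2ccccc2)c(C(=O)CC(O)c2ccc(OCc3ccccc3)cc2)c(O)cc1OCc1ccccc1 | intermediate
17 | 3-{2,6-bis(benzyloxy)-3-[(E)-3-(4-benzyloxyphenyl)prop-2-enoyl]-4-hydroxyphenyl}-5-hydroxy-7-methoxy-2-(4-methoxyphenyl)-4H-chromen-4-one | COc1ccc(cc1)-c1oc2cc(OC)cc(O)c2c(=O)c1-c1c(OCc2ccccc2)c(C(=O)/C=C/c2ccc(OCc3ccccc3)cc2)c(O)cc1OCc1ccccc1 | intermediate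
18 | rac-5,7-bis(benzyloxy)-2-[4-(benzyloxy)phenyl]-6-[5-hydroxy-7-methoxy-2-(4-methoxyphenyl)-4-oxo-4H-chromen-3-yl]chroman-4-one (racemic at C2) | COc1ccc(-c2oc3cc(OC)cc(O)c3c(=O)c2-c2c(OCc4ccccc4)cc3c(c2OCc5ccccc5)C(=O)CC(c6ccc(OCc7ccccc7)cc6)O3)cc1 | intermediate
19 | (2R)-5,7-bis(benzyloxy)-2-[4-(benzyloxy)phenyl]-6-[5-hydroxy-7-methoxy-2-(4-methoxyphenyl)-4-oxo-4H-chromen-3-yl]chroman-4-one | COc1ccc(-c2oc3cc(OC)cc(O)c3c(=O)c2-c2c(OCc4ccccc4)cc3c(c2OCc5ccccc5)C(=O)C[C@H](c6ccc(OCc7ccccc7)cc6)O3)cc1 | intermediate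
20 | (2R)-5,7-dihydroxy-6-[5-hydroxy-7-methoxy-2-(4-methoxyphenyl)-4-oxo-4H-chromen-3-yl]-2-(4-hydroxyphenyl)chroman-4-one (CNP0292254.1) | COc1ccc(-c2oc3cc(OC)cc(O)c3c(=O)c2-c2c(O)cc3c(c2O)C(=O)C[C@H](c2ccc(O)cc2)O3)cc1 | target

**Step count**
Total steps: 12. Longest linear sequence: 12 steps (from 1; compounds 6, 9 and 15 are bought and enter directly).

**Three steps most likely to fail**

Step 4 (Hoesch acylation). Anhydrous HCl may attack the allyl or benzyl ethers, and the nitrile may acylate its own electron-rich ring instead of phloroglucinol. The fallback avoids acid and electrophilic acylation; it sets out from 5 and 6 and comes back at 8. Nitrile 5 is reduced with i-Bu2AlH (toluene, −78 °C, aqueous HCl work-up) to 2-[4-(allyloxy)-2,6-bis(benzyloxy)phenyl]acetaldehyde F1. Phloroglucinol 6 is converted with chloromethyl methyl ether and i-Pr2NEt into 1,3,5-tris(methoxymethoxy)benzene F2, which is lithiated between two acetal oxygens (n-BuLi, THF, 0 °C) and added to F1 at −78 °C to give racemic 2-[4-(allyloxy)-2,6-bis(benzyloxy)phenyl]-1-[2,4,6-tris(methoxymethoxy)phenyl]ethan-1-ol F3. Dess–Martin oxidation (CH2Cl2, NaHCO3) gives 2-[4-(allyloxy)-2,6-bis(benzyloxy)phenyl]-1-[2,4,6-tris(methoxymethoxy)phenyl]ethan-1-one F4, and HCl in MeOH at 40 °C removes the three acetals to give 8.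

Step 7 (late acetylation). The hindered position between two alkoxy groups may react slowly, and the acidic medium may cost a benzyl or allyl group or acylate the 5-OH. The fallback replaces electrophilic acylation by halogenation and cross-coupling; it sets out from 12 and comes back at 14. Deallylation first (Pd(PPh3)4, morpholine, THF) gives 3-[2,6-bis(benzyloxy)-4-hydroxyphenyl]-5-hydroxy-7-methoxy-2-(4-methoxyphenyl)-4H-chromen-4-one F5. N-Iodosuccinimide (1.0 equiv, CH2Cl2, −20 °C) iodinates one of the two equivalent positions ortho to the new phenol to give 3-[2,6-bis(benzyloxy)-4-hydroxy-3-iodophenyl]-5-hydroxy-7-methoxy-2-(4-methoxyphenyl)-4H-chromen-4-one F6. Stille coupling with tributyl(1-ethoxyvinyl)stannane (PdCl2(PPh3)2, toluene, 90 °C) gives 3-[2,6-bis(benzyloxy)-3-(1-ethoxyethenyl)-4-hydroxyphenyl]-5-hydroxy-7-methoxy-2-(4-methoxyphenyl)-4H-chromen-4-one F7, and 1 M HCl in THF hydrolyses the enol ether to 14.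

Step 11 (kinetic resolution). The peri benzyloxy group and the bulky 6-aryl substituent may slow the reduction and lower the selectivity factor, and rotamers about the inter-unit axis may behave as different substrates. The fallback replaces catalytic resolution by physical separation; it sets out from 18 and comes back at 19. Preparative supercritical-fluid chromatography on amylose tris(3,5-dimethylphenylcarbamate) (CO2/MeOH) separates 19 from (2S)-5,7-bis(benzyloxy)-2-[4-(benzyloxy)phenyl]-6-[5-hydroxy-7-methoxy-2-(4-methoxyphenyl)-4-oxo-4H-chromen-3-yl]chroman-4-one F8. F8 is re-racemised to 18 (NaOAc, EtOH, reflux, by ring opening to chalcone 17 and re-closure) and recycled.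

**Further compounds**
F1 | step 4 | 2-[4-(allyloxy)-2,6-bis(benzyloxy)phenyl]acetaldehyde | O=CCc1c(OCc2ccccc2)cc(OCC=C)cc1OCc1ccccc1
F2 | step 4 | 1,3,5-tris(methoxymethoxy)benzene | COCOc1cc(OCOC)cc(OCOC)c1
F3 | step 4 | 2-[4-(allyloxy)-2,6-bis(benzyloxy)phenyl]-1-[2,4,6-tris(methoxymethoxy)phenyl]ethan-1-ol (racemic) | OC(Cc1c(OCc2ccccc2)cc(OCC=C)cc1OCc1ccccc1)c1c(OCOC)cc(OCOC)cc1OCOC
F4 | step 4 | 2-[4-(allyloxy)-2,6-bis(benzyloxy)phenyl]-1-[2,4,6-tris(methoxymethoxy)phenyl]ethan-1-one | O=C(Cc1c(OCc2ccccc2)cc(OCC=C)cc1OCc1ccccc1)c1c(OCOC)cc(OCOC)cc1OCOC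
F5 | step 7 | 3-[2,6-bis(benzyloxy)-4-hydroxyphenyl]-5-hydroxy-7-methoxy-2-(4-methoxyphenyl)-4H-chromen-4-one | COc1ccc(cc1)-c1oc2cc(OC)cc(O)c2c(=O)c1-c1c(OCc2ccccc2)cc(O)cc1OCc1ccccc1
F6 | step 7 | 3-[2,6-bis(benzyloxy)-4-hydroxy-3-iodophenyl]-5-hydroxy-7-methoxy-2-(4-methoxyphenyl)-4H-chromen-4-one | COc1ccc(cc1)-c1oc2cc(OC)cc(O)c2c(=O)c1-c1c(OCc2ccccc2)c(I)c(O)cc1OCc1ccccc1
F7 | step 7 | 3-[2,6-bis(benzyloxy)-3-(1-ethoxyethenyl)-4-hydroxyphenyl]-5-hydroxy-7-methoxy-2-(4-methoxyphenyl)-4H-chromen-4-one | COc1ccc(cc1)-c1oc2cc(OC)cc(O)c2c(=O)c1-c1c(OCc2ccccc2)c(C(=C)OCC)c(O)cc1OCc1ccccc1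
F8 | step 11 | (2S)-5,7-bis(benzyloxy)-2-[4-(benzyloxy)phenyl]-6-[5-hydroxy-7-methoxy-2-(4-methoxyphenyl)-4-oxo-4H-chromen-3-yl]chroman-4-one | COc1ccc(-c2oc3cc(OC)cc(O)c3c(=O)c2-c2c(OCc4ccccc4)cc3c(c2OCc5ccccc5)C(=O)C[C@@H](c6ccc(OCc7ccccc7)cc6)O3)cc1
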